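**Retrosynthetic overview** (daucane locants: C1 quaternary fusion carbon, C4 carbinol carbon, C5 fusion CH, C6 oxygenated carbon, C7=C8 alkene)
1. C6–O ester last: target ⇒ 4,6-diol + 4-acetoxybenzoyl chloride; the 6-carbinol ⇒ the 6-ketone by 4-OH-directed hydride delivery.
2. Five-membered ring (closed second): C4–C5 bond ⇒ intramolecular aldol of a cycloheptenone onto the isopropyl ketone, which also creates the 4-OH.
3. Seven-membered ring (closed first): C6–C7 bond ⇒ acylium–olefin cyclisation of an acyclic C15 keto acid through the tertiary C8 cation.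
4. Acyclic keto acid ⇒ oxidative cleavage of the C4–C6 bond of a 3,3-disubstituted menthone.
5. That ketone ⇒ piperitone + a C5 Grignard reagent by Cu-catalysed asymmetric conjugate addition, which sets C1, the only stereocentre carried through.

Assumption: piperitone is used as the racemate (any enantiomeric composition will do), because its stereocentre becomes a ketone carbon in step 2.

**Step 1**
Reactants: 1 piperitone (3-methyl-6-(propan-2-yl)cyclohex-2-en-1-one); 2 4-bromo-2-methylbut-1-ene
Product: 4 (5R)-5-methyl-5-(3-methylbut-3-en-1-yl)-2-(propan-2-yl)cyclohexan-1-one (both C2 epimers), via Grignard reagent 3 (not isolated)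
Conditions: Mg, Et2O, 35 °C; then 1, Cu(OTf)2 (3 mol%), chiral C2-symmetric imidazolinium salt (NHC precursor, 4 mol%), Et2O, −30 °C; aq. NH4Cl
Reagents that add atoms: none
Why: Cu(OTf)2/NHC-catalysed asymmetric conjugate addition of the Grignard reagent to the β-methyl enone (Alexakis-type) creates the all-carbon quaternary centre (daucane C1) under catalyst control, the ligand enantiomer being chosen for the (5R) product, while the epimerisable C2 centre inherited from 1 does not matter because it becomes a carbonyl carbon in step 2.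

**Step 2**
Reactants: 4 (5R)-5-methyl-5-(3-methylbut-3-en-1-yl)-2-(propan-2-yl)cyclohexan-1-one
Product: 7 (3S)-3,7-dimethyl-3-(3-methylbut-3-en-1-yl)-6-oxooctanoic acid, via hydroperoxide 5 (not isolated), via hydroxy ketone 6 (not isolated)
Conditions: KOtBu (0.3 equiv), O2 (1 atm), P(OEt)3, THF–tBuOH, −20 °C; then NaIO4, THF–H2O, 23 °C
Reagents that add atoms: dioxygen, O=O; sodium periodate, [Na+].[O-][I](=O)(=O)=O
Why: Gardner α-hydroxylation (the more substituted potassium enolate is oxygenated by O2 and the hydroperoxide is reduced in situ by the phosphite) followed by Malaprade-type periodate cleavage of the α-ketol opens the menthane ring between the carbonyl and the isopropyl-bearing carbon, and no stereocentre of the product is involved because C1 is remote and the oxidised carbon becomes a ketone.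

**Step 3**
Reactants: 7 (3S)-3,7-dimethyl-3-(3-methylbut-3-en-1-yl)-6-oxooctanoic acid
Product: 10 (6S)-3,6-dimethyl-6-(4-methyl-3-oxopentyl)cyclohept-2-en-1-one, via acid chloride 8 (not isolated), via chloro ketone 9 (not isolated)
Conditions: (COCl)2, DMF (cat.), CH2Cl2, 0 °C; SnCl4, CH2Cl2, −78 °C; then DBU, 23 °C
Reagents that add atoms: none
Why: Intramolecular Friedel–Crafts-type acylation of the 1,1-disubstituted alkene by the SnCl4-activated acid chloride (acylium–olefin cyclisation, 7-endo, Markovnikov) closes the seven-membered ring through the tertiary C8 carbocation, and dehydrochlorination of the resulting β-chloro ketone gives the conjugated enone without touching C1.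

**Step 4**
Reactants: 10 (6S)-3,6-dimethyl-6-(4-methyl-3-oxopentyl)cyclohept-2-en-1-one
Product: 11 (3R,3aR,8aS)-3-hydroxy-6,8a-dimethyl-3-(propan-2-yl)-2,3,3a,7,8,8a-hexahydroazulen-4(1H)-one
Conditions: KOtBu (0.3 equiv), tBuOH–THF (1:4), −10 → 0 °C; AcOH quench
Reagents that add atoms: none
Why: Reversible intramolecular aldol addition of the α′-enolate (C5) to the isopropyl ketone closes the five-membered ring and creates the C4 tertiary alcohol, and under these equilibrating (retro-aldol and C5-epimerising) conditions the product is expected, though not proven, to collect as the hydrogen-bonded isomer with 4-OH cis and isopropyl trans to the C5–C6 bond and a trans ring fusion, so that C4 and C5 are set by thermodynamic control relative to C1.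

**Step 5**
Reactants: 11 (3R,3aR,8aS)-3-hydroxy-6,8a-dimethyl-3-(propan-2-yl)-2,3,3a,7,8,8a-hexahydroazulen-4(1H)-one
Product: 12 (3R,3aS,4S,8aS)-6,8a-dimethyl-3-(propan-2-yl)-1,2,3,3a,4,7,8,8a-octahydroazulene-3,4-diol
Conditions: Me4NBH(OAc)3, MeCN–AcOH (1:1), −30 °C
Reagents that add atoms: none
Why: Evans–Saksena hydroxyl-directed reduction, in which the C4 oxygen binds the triacetoxyborohydride and delivers hydride intramolecularly in a 1,2-fashion to the β face of the C6 ketone, gives the 6α-alcohol (1,3-anti diol) that external hydride attack from the open α face would not give.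

**Step 6**
Reactants: 12 (3R,3aS,4S,8aS)-6,8a-dimethyl-3-(propan-2-yl)-1,2,3,3a,4,7,8,8a-octahydroazulene-3,4-diol; 13 4-acetoxybenzoyl chloride
Product: 15 (3R,3aS,4S,8aS)-3-hydroxy-6,8a-dimethyl-3-(propan-2-yl)-1,2,3,3a,4,7,8,8a-octahydroazulen-4-yl 4-hydroxybenzoate (target), via acetate ester 14 (not isolated)
Conditions: Et3N, DMAP (cat.), CH2Cl2, 0 → 23 °C; then pyrrolidine, 23 °C
Reagents that add atoms: none
Why: DMAP-catalysed acylation (nucleophilic acyl substitution) takes place only at the secondary allylic C6 hydroxyl with retention, the tertiary C4 hydroxyl being inert, and the far more electrophilic aryl acetate is then removed chemoselectively by aminolysis with pyrrolidine to free the phenol.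

**Compound list**
1 | piperitone, 3-methyl-6-(propan-2-yl)cyclohex-2-en-1-one (racemate) | CC1=CC(=O)C(CC1)C(C)C | starting material
2 | 4-bromo-2-methylbut-1-ene | CC(=C)CCBr | starting material
3 | (3-methylbut-3-en-1-yl)magnesium bromide | CC(=C)CC[Mg]Br | intermediate
4 | (5R)-5-methyl-5-(3-methylbut-3-en-1-yl)-2-(propan-2-yl)cyclohexan-1-one (both C2 epimers) | O=C1C[C@@](C)(CCC(C)=C)CCC1C(C)C | intermediate
5 | (5S)-2-hydroperoxy-5-methyl-5-(3-methylbut-3-en-1-yl)-2-(propan-2-yl)cyclohexan-1-one (both C2 epimers) | O=C1C[C@@](C)(CCC(C)=C)CCC1(OO)C(C)C | intermediate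
6 | (5S)-2-hydroxy-5-methyl-5-(3-methylbut-3-en-1-yl)-2-(propan-2-yl)cyclohexan-1-one (both C2 epimers) | O=C1C[C@@](C)(CCC(C)=C)CCC1(O)C(C)C | intermediate
7 | (3S)-3,7-dimethyl-3-(3-methylbut-3-en-1-yl)-6-oxooctanoic acid | OC(=O)C[C@@](C)(CCC(C)=C)CCC(=O)C(C)C | intermediate
8 | (3S)-3,7-dimethyl-3-(3-methylbut-3-en-1-yl)-6-oxooctanoyl chloride | ClC(=O)C[C@@](C)(CCC(C)=C)CCC(=O)C(C)C | intermediate
9 | (6R)-3-chloro-3,6-dimethyl-6-(4-methyl-3-oxopentyl)cycloheptan-1-one (both C3 epimers) | CC1(Cl)CC(=O)C[C@@](C)(CC1)CCC(=O)C(C)C | intermediate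
10 | (6S)-3,6-dimethyl-6-(4-methyl-3-oxopentyl)cyclohept-2-en-1-one | CC1=CC(=O)C[C@@](C)(CC1)CCC(=O)C(C)C | intermediate
11 | (3R,3aR,8aS)-3-hydroxy-6,8a-dimethyl-3-(propan-2-yl)-2,3,3a,7,8,8a-hexahydroazulen-4(1H)-one | CC1=CC(=O)[C@@H]2[C@@](C)(CC1)CC[C@@]2(O)C(C)C | intermediate
12 | (3R,3aS,4S,8aS)-6,8a-dimethyl-3-(propan-2-yl)-1,2,3,3a,4,7,8,8a-octahydroazulene-3,4-diol | CC1=C[C@H](O)[C@@H]2[C@@](C)(CC1)CC[C@@]2(O)C(C)C | intermediate
13 | 4-acetoxybenzoyl chloride | CC(=O)Oc1ccc(cc1)C(Cl)=O | starting material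
14 | (3R,3aS,4S,8aS)-3-hydroxy-6,8a-dimethyl-3-(propan-2-yl)-1,2,3,3a,4,7,8,8a-octahydroazulen-4-yl 4-(acetyloxy)benzoate | CC1=C[C@H](OC(=O)c2ccc(OC(C)=O)cc2)[C@@H]2[C@@](C)(CC1)CC[C@@]2(O)C(C)C | intermediate
15 | (3R,3aS,4S,8aS)-3-hydroxy-6,8a-dimethyl-3-(propan-2-yl)-1,2,3,3a,4,7,8,8a-octahydroazulen-4-yl 4-hydroxybenzoate | CC1=C[C@H](OC(=O)c2ccc(O)cc2)[C@@H]2[C@@](C)(CC1)CC[C@@]2(O)C(C)C | target

**Total step count:** 6. **Longest linear sequence:** 6 steps (from 1).

**Three steps most likely to fail**

Step 4 is the weakest step. The enolates of the saturated ketone and the extended dienolate compete with the C5 enolate, and a C3-to-C8 Michael addition would be irreversible. The kinetically preferred closure is cis-fused, so the trans-fused ketol 11 depends on full equilibration, and its thermodynamic preference is an expectation, not a known fact. Dehydration is a further drain. The fallback sets the same centres by reagent-directed steps instead of equilibration. Setting out from 10, hot methanolic KOH drives the closure through to dehydration and gives the cross-conjugated dienone (8aS)-6,8a-dimethyl-3-(propan-2-yl)-2,7,8,8a-tetrahydroazulen-4(1H)-one F1. NaBH4/CeCl3·7H2O reduces it from the face opposite the angular methyl to the 6β-alcohol (4R,8aS)-6,8a-dimethyl-3-(propan-2-yl)-1,2,4,7,8,8a-hexahydroazulen-4-ol F2. VO(acac)2/tBuOOH epoxidises the tetrasubstituted alkene syn to that hydroxyl to give 4β,5β-epoxydauc-7-en-6β-ol F3, and Dess–Martin periodinane gives the epoxy enone 4β,5β-epoxydauc-7-en-6-one F4. SmI2 (THF–MeOH, −78 °C) then opens the epoxide at C5 with the C4–O bond kept, and the samarium enolate is protonated to the isomer with C6 trans to isopropyl, which rejoins the route at 11.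

Step 3 may fail because a 7-endo alkene acylation must compete with acylation of the enol of the free ketone and with cationic oligomerisation. Setting out from 7 through its acid chloride 8, Stille coupling with Bu3SnCH=CH2 (Pd(PPh3)4, THF, 50 °C) gives the vinyl ketone (5S)-5,9-dimethyl-5-(3-methylbut-3-en-1-yl)dec-1-ene-3,8-dione F5. Ring-closing metathesis with the second-generation Hoveyda–Grubbs catalyst RuCl2(=CH–C6H4-2-OiPr)(H2IMes) (CH2Cl2, 40 °C) then closes the seven-membered ring and rejoins the route at 10.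

Step 2 may fail if oxygenation occurs at the neopentyl C6 methylene instead of the isopropyl-bearing carbon, or if the hindered α-ketol resists periodate. The fallback also removes the α′-stereocentre that could erode selectivity in step 1. Setting out from the Grignard reagent 3, the same Cu(OTf)2/NHC conjugate addition is run on 3-methylcyclohex-2-en-1-one F6 to give (3R)-3-methyl-3-(3-methylbut-3-en-1-yl)cyclohexan-1-one F7. Nitrosation (tBuONO, KOtBu) at the only unhindered α-methylene gives the α-oximino ketone (5S)-2-(hydroxyimino)-5-methyl-5-(3-methylbut-3-en-1-yl)cyclohexan-1-one F8. Beckmann fragmentation (TsCl, aq. NaOH) gives the cyano acid (3S)-5-cyano-3-methyl-3-(3-methylbut-3-en-1-yl)pentanoic acid F9. iPrMgCl (CuBr·SMe2 cat., then H3O+) converts the nitrile into the isopropyl ketone and rejoins the route at 7.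

**Further compounds**
F1 | step 4 | (8aS)-6,8a-dimethyl-3-(propan-2-yl)-2,7,8,8a-tetrahydroazulen-4(1H)-one | CC1=CC(=O)C2=C(CC[C@]2(C)CC1)C(C)C
F2 | step 4 | (4R,8aS)-6,8a-dimethyl-3-(propan-2-yl)-1,2,4,7,8,8a-hexahydroazulen-4-ol | CC1=C[C@@H](O)C2=C(CC[C@]2(C)CC1)C(C)C
F3 | step 4 | 4β,5β-epoxydauc-7-en-6β-ol (epoxide oxygen syn to the C6 hydroxyl) | CC1=C[C@@H](O)[C@]23O[C@@]2(C(C)C)CC[C@]3(C)CC1
F4 | step 4 | 4β,5β-epoxydauc-7-en-6-one | CC1=CC(=O)[C@]23O[C@@]2(C(C)C)CC[C@]3(C)CC1
F5 | step 3 | (5S)-5,9-dimethyl-5-(3-methylbut-3-en-1-yl)dec-1-ene-3,8-dione | C=CC(=O)C[C@@](C)(CCC(C)=C)CCC(=O)C(C)C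
F6 | step 2 | 3-methylcyclohex-2-en-1-one | CC1=CC(=O)CCC1
F7 | step 2 | (3R)-3-methyl-3-(3-methylbut-3-en-1-yl)cyclohexan-1-one | O=C1C[C@@](C)(CCC(C)=C)CCC1
F8 | step 2 | (5S)-2-(hydroxyimino)-5-methyl-5-(3-methylbut-3-en-1-yl)cyclohexan-1-one | O=C1C[C@@](C)(CCC(C)=C)CCC1=NO
F9 | step 2 | (3S)-5-cyano-3-methyl-3-(3-methylbut-3-en-1-yl)pentanoic acid | OC(=O)C[C@@](C)(CCC(C)=C)CCC#N
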